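## The problem

Cycloshizukaol A (39) is a C2-symmetric twelve-membered carbocycle in which two identical lindenane units are joined head to tail, the C15 methylene on C4 of each unit being bonded to the quaternary C11 of the other. Each unit is a cyclopropane-fused cyclopentene (ring A: C1, C3, C4, C5 and C10, with the C1–C2–C3 three-membered ring) fused across C5–C10 to a cyclohexenone (ring B), and the C4=C5 and C6=C7 double bonds make the C8 ketone a linear dienone. Of the five stereocentres per unit, the quaternary C10 can direct its neighbour C9 and, through a cis ring fusion at C5, the cyclopropane carbons C1 and C3. C11 cannot be directed in this way, because it sits outside the ring on sp2 C7, so it has to be set while C7 is still sp3 and held in a ring. The groups that limit the choice of reagents are the dienone (conjugate addition, γ-deprotonation), the C8/C9 α-ketol (epimerisation or ketol shift in acid or base), the vinylcyclopropane and the two neopentyl carbons C11 and C15. The feature that invites a photochemical solution is ring A at the ketone oxidation level: it is a bicyclo[3.1.0]hexan-2-one whose acyl carbon C4 sits on cyclopropane carbon C3, which is the product of a 1,2-acyl shift in a cyclohex-3-enone C4(=O)–C2–C3=C1. The same C4 oxygen later becomes the enol triflate that carries the C4–C15 bond, and the C2 symmetry means that one monomer with both coupling functions is enough.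

## Retrosynthesis

In a monomer the methylene on C11, which becomes C15 of the partner unit, is written C15'.

**39 to open dimer 36.** After removal of the two silyl ethers (38), one C4–C15 bond of the macrocycle is cut. This is preferred over cutting C11–C15, which would create the remote C11 centre during ring closure, and over C7–C11, which would join a tertiary nucleophile to an sp2 carbon. The precursor is the open head-to-tail dimer 36, with an alkenyl bromide at C4 of one unit and a neopentyl iodide at C15' of the other. Zinc must insert into the alkyl iodide only (37), and palladium must then close the twelve-membered ring faster than chains grow.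

**36 to monomer 32.** The second C4–C15 bond is cut in the same way. Bromide 36 comes from stannane 35, and 35 from triflate 32 and the zinc reagent 34 of stannane 33, which is itself made from 32. The trimethylstannyl group hides the C4 electrophile of the nucleophilic half, so the first coupling can only stop at the dimer. A one-pot cyclodimerization of 32 would be shorter but leaves the chain length to statistics. The cut halves the problem: one monomer 32, with an alkenyl triflate at C4 and a neopentyl iodide at C15', supplies both halves.

**32 to keto-lactone 28.** The C6=C7 bond is removed (31, 30) and the C12 methyl ester is tied back to the C9 oxygen as a δ-lactone (29). In this bicyclo[3.3.1] lactone, C7 and C9 are bridgeheads, so the C8 ketone cannot enolise and C11 is the only acidic position. One face of the C11 enolate is covered by ring B, so the C11–C15' bond is cut there (28). The alternative, alkylating an exocyclic ester enolate on the open chain, offers no facial control. Methanolysis of the lactone later returns exactly the C9–OH/CO2Me pair of the target.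

**28 to tricyclic ketone 21.** The lactone is opened to hydroxy acid 27 and ester 26, and the C7–C11 bond is cut back to ketone 24 and bromo ester 25. Ketone 24 comes from 23 and enol triflate 22 by regioselective reductive opening of the aryl acetal. Triflate 22 comes from ketone 21. Making the triflate first removes the only enolisable hydrogen next to C4 and places C4=C5 before any base is used on ring B.

**21 to decalone 20 (key step).** The C3–C4 and C1–C2 bonds are cut and C2–C4 is restored. This turns the strained tricycle into a cis-fused cyclohex-3-enone. Cutting the cyclopropane alone (carbene addition) would leave the five-membered ring to be made separately; here both rings come from a six-membered ring that metathesis can close. The forward reaction must be a triplet process and must bridge C4 to the face of C3 away from the C10 methyl. The trans-fused C8/C9 acetal of 20 is there to secure this.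

**20 to aldehyde 16.** The ketone is taken back to alcohol 19, the C1=C3 bond is cut by metathesis (18), and the C2–C4 bond is cut back to aldehyde 16 and allylmagnesium bromide 17. Carrying the β,γ-enone from an earlier stage would risk conjugation, so the alkene and the ketone are made in the last two steps before irradiation.

**16 to cyclohexene 10.** The vinyl group is traced to a silyl-protected alkyne (15, 14, 13), which is inert to metathesis and peracid. The trans-diol acetal (13, 12) is traced to the β-epoxide 11 of cyclohexene 10. Trans-diaxial opening gives the C9 oxygen on the methyl face and the C8 oxygen on the other, which is what a locking trans-fused acetal needs.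

**10 to commercial materials.** The C8=C9 bond is cut by metathesis (9, 8, 7) and the C5–C10 bond by an Ireland–Claisen rearrangement of ester 5 via boron ketene acetal 6. Ester 5 is made from enynol 3 (from commercial 1 through 2) and hex-5-enoic acid 4. The rearrangement sets the quaternary C10 and C5 together, with the cis relation between C4 and C1 that both ring closures require.

## Roads not taken

**Alternative 1: crossed benzoin closure of ring B.** The cut is C8–C9. An N-heterocyclic carbene would turn a C8 dienal into an acyl anion equivalent that adds to a neopentyl C9 aldehyde on C10, giving the C4 triflate α-hydroxy dienone A1.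

- Merits: the α-ketol and the dienone appear in one step, and C11 arrives ready-made with the side chain, so the centre that costs the chosen plan four steps and a lactone detour (steps 20 to 23) is bought with a building block. A1 differs from monomer 32 only in its protecting groups and the halide. In convergence and in the handling of C11 this road is better.
- Weak points: the acyl anion equivalent of a dienal can react as a homoenolate or vinylogously. The acceptor aldehyde sits on a quaternary carbon next to a cyclopropane. The C9 configuration would rest on catalyst control at a hindered centre. The bicyclo[3.1.0] unit must already exist, so the cyclopropane problem is only moved.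
- What the chosen plan sets against it: C9 is fixed early by an epoxide opening of known course, and the photochemical step makes the cyclopropane and the five-membered ring together from a ring that is easy to build.

**Alternative 2: intramolecular Diels–Alder across a cis-cyclopropane tether.** The cuts are C5–C10 and C8–C9. A 1-silyloxy diene (C5=C6–C7=C8) tethered through the C4 ketal and the cis-cyclopropane to an E-alkenylboronate (C10=C9) would cycloadd on heating, giving the C9 boronate A2.

- Merits: two rings, two bonds, the quaternary C10 and C9 in one thermal step, with the alkene geometry transferred stereospecifically. In bond economy this matches the chosen key step, and it sets more stereocentres.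
- Weak points: the dienophile is an unactivated trisubstituted alkenylboronate that must form a quaternary centre. The diene carries the bulky C11 group at C7. The short cis-cyclopropane tether restricts the approach geometry, so the required high temperature competes with silyl dienol ether decomposition. After the cycloaddition C8 and C9 still have to be brought to the ketol oxidation pattern through a C–B oxidation.
- What the chosen plan sets against it: every bond is made under mild conditions of known type, and the ketol oxidation pattern is in place without a C–B oxidation.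

**Alternative 3: silyloxyfuran Diels–Alder annulation of ring B.** The cuts are C5–C6 and C9–C10. A 4-substituted 3-silyloxyfuran would add endo to the C5=C10 bond of a cyclopropane-fused cyclopentenone, anti to the cyclopropane, giving the oxa-bridged adduct A3.

- Merits: the most convergent of the four routes. Ring B comes from two fragments of similar size, C11 is again in a building block, and β-elimination of the oxygen bridge from the C4 enolate would reveal the C9 hydroxyl and the dienone directly.
- Weak points: the dienophile is a tetrasubstituted, β-methyl enone, which is a poor partner for a furan whose cycloadditions are reversible. Regiochemistry and endo/exo selectivity are both open. The quaternary C10 must form in the crowded bay next to the cyclopropane.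
- What the chosen plan sets against it: it is longer, but the quaternary C10 is made by a sigmatropic rearrangement with a predictable chair transition state and not in a reversible cycloaddition.

Key step: step 16

## Route

Atom numbers C1–C15 are those of the lindenane skeleton of the target throughout; in a monomer the methylene on C11, which becomes C15 of the partner unit, is written C15'.

Assumption: the (R,R)-configured bis-sulfonamide bromoborane of step 3 is taken to deliver (2S,3R)-7; if its facial sense is the opposite, the (S,S)-enantiomer is used and nothing else changes.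

Remark: compounds 13–22 are mixtures of epimers at the acetal carbon, 18 and 19 at the C4 carbinol, and 26–28 at C11; these centres are drawn without configuration and are all removed or reset later.

Step 1
Reactants: 1 (Z)-3-methylpent-2-en-4-yn-1-ol
Product: 3 (Z)-3-methyl-5-(trimethylsilyl)pent-2-en-4-yn-1-ol, via bis-silyl ether 2 (not isolated)
Conditions: EtMgBr (2.2 equiv), THF, 0 → 40 °C; Me3SiCl (2.3 equiv), 0 °C → rt; 1 M HCl, rt
Reagents that add atoms: chlorotrimethylsilane, C[Si](C)(C)Cl
Why: Double deprotonation and silylation, then selective hydrolysis of the labile O–Si bond; the C-silyl group masks the alkyne against base and metathesis in the steps that follow.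

Step 2
Reactants: 3 (Z)-3-methyl-5-(trimethylsilyl)pent-2-en-4-yn-1-ol; 4 hex-5-enoic acid
Product: 5 (Z)-3-methyl-5-(trimethylsilyl)pent-2-en-4-yn-1-yl hex-5-enoate
Conditions: DCC, DMAP (cat.), CH2Cl2, 0 °C → rt
Reagents that add atoms: none
Why: Steglich esterification of a primary allylic alcohol; the Z alkene geometry is untouched.

Step 3
Reactants: 5 (Z)-3-methyl-5-(trimethylsilyl)pent-2-en-4-yn-1-yl hex-5-enoate
Product: 7 (2S,3R)-2-(but-3-en-1-yl)-3-methyl-3-[(trimethylsilyl)ethynyl]pent-4-enoic acid, via boron ketene acetal 6 (not isolated)
Conditions: (4R,5R)-2-bromo-4,5-diphenyl-1,3-bis{[3,5-bis(trifluoromethyl)phenyl]sulfonyl}-1,3,2-diazaborolidine (1.2 equiv), Et3N, toluene–hexane, −78 °C; then −20 → 4 °C; aqueous work-up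
Reagents that add atoms: none
Why: Enantioselective Ireland–Claisen rearrangement through a chair transition state, a reaction type established for esters that form a quaternary carbon next to a tertiary one. The boron ketene acetal formed with Et3N in toluene–hexane has the butenyl chain cis to the allyloxy oxygen and trans to O–B; with the Z alkene (alkynyl cis to CH2O) this places C4 and the alkynyl group cis on the future ring B, with H5 cis to the C10 methyl. The C2-symmetric boron controller chooses between the two enantiomeric chairs and so sets C5 (S) and C10 (R).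

Step 4
Reactants: 7 (2S,3R)-2-(but-3-en-1-yl)-3-methyl-3-[(trimethylsilyl)ethynyl]pent-4-enoic acid
Product: 8 (2S,3R)-2-(but-3-en-1-yl)-3-methyl-3-[(trimethylsilyl)ethynyl]pent-4-en-1-ol
Conditions: LiAlH4, Et2O, 0 °C → rt
Reagents that add atoms: none
Why: Hydride reduction of the acid; isolated alkenes and the silylalkyne are inert and no stereocentre is touched.

Step 5
Reactants: 8 (2S,3R)-2-(but-3-en-1-yl)-3-methyl-3-[(trimethylsilyl)ethynyl]pent-4-en-1-ol
Product: 9 (2S,3R)-2-(but-3-en-1-yl)-3-methyl-3-[(trimethylsilyl)ethynyl]pent-4-en-1-yl acetate
Conditions: Ac2O, pyridine, DMAP (cat.), CH2Cl2, rt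
Reagents that add atoms: acetic anhydride, CC(=O)OC(C)=O
Why: Acylation; the acetate stops the C4 oxygen from opening the epoxide of step 8 in a 5-exo fashion and is removed together with the alkynyl silane in step 10.

Step 6
Reactants: 9 (2S,3R)-2-(but-3-en-1-yl)-3-methyl-3-[(trimethylsilyl)ethynyl]pent-4-en-1-yl acetate
Product: 10 [(1S,2R)-2-methyl-2-[(trimethylsilyl)ethynyl]cyclohex-3-en-1-yl]methyl acetate
Conditions: RuCl2(H2IMes)(PCy3)(=CHPh) (second-generation Grubbs catalyst, 3 mol%), CH2Cl2 (5 mM), 40 °C
Reagents that add atoms: none
Why: Ring-closing metathesis of the two terminal alkenes closes ring B at C8=C9; the internal silylalkyne does not enter enyne metathesis under these conditions.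

Step 7
Reactants: 10 [(1S,2R)-2-methyl-2-[(trimethylsilyl)ethynyl]cyclohex-3-en-1-yl]methyl acetate
Product: 11 the C8–C9 epoxide of 10 with the oxirane oxygen on the face of the C10 methyl group
Conditions: m-CPBA, NaHCO3, CH2Cl2, 0 °C
Reagents that add atoms: 3-chloroperoxybenzoic acid, OOC(=O)c1cccc(Cl)c1
Why: Peracid epoxidation. In the favoured half-chair the slim alkynyl group is pseudoaxial and covers the face of C9 opposite the methyl, while the methyl and the acetoxymethyl group are pseudoequatorial, so the oxygen should enter syn to the methyl and set C8 and C9 of the epoxide.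

Step 8
Reactants: 11 the C8–C9 epoxide of 10 with the oxirane oxygen on the face of the C10 methyl group
Product: 12 [(1S,2R,3R,4R)-3,4-dihydroxy-2-methyl-2-[(trimethylsilyl)ethynyl]cyclohexyl]methyl acetate
Conditions: HClO4 (cat.), THF–H2O (3:1), rt
Reagents that add atoms: water, O
Why: Acid-catalysed trans-diaxial epoxide opening (Fürst–Plattner). Water attacks C8, the carbon remote from the quaternary centre, with inversion, so C9–OH stays cis to the methyl and C8–OH is trans to it.

Step 9
Reactants: 12 [(1S,2R,3R,4R)-3,4-dihydroxy-2-methyl-2-[(trimethylsilyl)ethynyl]cyclohexyl]methyl acetate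
Product: 13 the 4-methoxybenzylidene acetal of 12 (trans-fused dioxolane on O8 and O9)
Conditions: 4-MeOC6H4CH(OMe)2, PPTS (cat.), 4 Å molecular sieves, CH2Cl2, rt
Reagents that add atoms: 4-methoxybenzaldehyde dimethyl acetal, COc1ccc(C(OC)OC)cc1
Why: Acetal exchange. A trans-fused dioxolane can only span two equatorial oxygens, so it holds ring B in the chair with the C10 methyl axial; this is the conformational lock used in step 16 and the handle for differentiating O8 and O9 in step 18.

Step 10
Reactants: 13 the 4-methoxybenzylidene acetal of 12 (trans-fused dioxolane on O8 and O9)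
Product: 14 the primary alcohol with a free ethynyl group on C10 (acetate and alkynyl silane of 13 removed)
Conditions: K2CO3, MeOH, rt
Reagents that add atoms: none
Why: Methanolysis cleaves the acetate and the C(sp)–Si bond in one operation; the acetal is stable to base.

Step 11
Reactants: 14 the primary alcohol with a free ethynyl group on C10 (acetate and alkynyl silane of 13 removed)
Product: 15 the corresponding C10 vinyl compound
Conditions: H2 (1 atm), Pd/CaCO3 poisoned with Pb(OAc)2 (Lindlar catalyst), quinoline, EtOAc, rt
Reagents that add atoms: none
Why: Lindlar semihydrogenation of a terminal alkyne stops at the alkene and reveals the C1 vinyl group.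

Step 12
Reactants: 15 the corresponding C10 vinyl compound
Product: 16 the C4 aldehyde (formyl group on C5 cis to the C10 vinyl group)
Conditions: Dess–Martin periodinane, NaHCO3, CH2Cl2, 0 °C → rt
Reagents that add atoms: none
Why: Buffered periodinane oxidation; the axial α-stereocentre C5 is epimerisable, so the aldehyde is used at once without exposure to base.

Step 13
Reactants: 16 the C4 aldehyde (formyl group on C5 cis to the C10 vinyl group); 17 allylmagnesium bromide
Product: 18 the homoallylic alcohols at C4 (both carbinol epimers)
Conditions: THF, −78 °C; aqueous NH4Cl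
Reagents that add atoms: none
Why: Grignard addition is fast at −78 °C and outruns enolisation of the aldehyde; the new carbinol centre is oxidised away in step 15.

Step 14
Reactants: 18 the homoallylic alcohols at C4 (both carbinol epimers)
Product: 19 the cis-fused octalinols with C1=C3 in ring A (C4–OH epimers)
Conditions: RuCl2(H2IMes)(PCy3)(=CHPh) (second-generation Grubbs catalyst, 5 mol%), CH2Cl2 (5 mM), 40 °C
Reagents that add atoms: none
Why: Ring-closing metathesis between the equatorial C10 vinyl group and the axial C5 side chain closes the six-membered ring A; the cis ring fusion is fixed by the relative configuration set in step 3.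

Step 15
Reactants: 19 the cis-fused octalinols with C1=C3 in ring A (C4–OH epimers)
Product: 20 (5S,8R,9R,10S) cis-fused β,γ-unsaturated decalone: C4 ketone, C1=C3 alkene, C10 methyl, 4-methoxybenzylidene acetal on O8 (trans to the methyl) and O9 (cis to the methyl)
Conditions: Dess–Martin periodinane, NaHCO3, CH2Cl2, 0 °C
Reagents that add atoms: none
Why: Neutral, buffered oxidation gives the β,γ-enone without migration of the double bond into conjugation and without epimerisation at C5.

Step 16
Reactants: 20 (5S,8R,9R,10S) cis-fused β,γ-unsaturated decalone: C4 ketone, C1=C3 alkene, C10 methyl, 4-methoxybenzylidene acetal on O8 (trans to the methyl) and O9 (cis to the methyl)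
Product: 21 (1R,3S,5S,8R,9R,10S) tricyclic ketone: cyclopropane C1–C2–C3 fused to the C4 cyclopentanone, C2 on the face of the C10 methyl, ring B and its acetal unchanged
Conditions: hν (300 nm lamps, Pyrex), acetone (degassed, 5 mM), rt
Reagents that add atoms: none
Why: Triplet energy transfer from acetone excites the β,γ-enone; the acyl carbon C4 bonds to C3, the C2–C4 bond of the resulting cyclopropyloxy diradical breaks, and the 1,3-diradical at C2 and C1 closes. This is the oxa-di-π-methane rearrangement, known for ring-fused cyclohex-3-enones. The five-membered ring forms by the transannular C3–C4 bond (a formal 1,2-acyl shift) and the three-membered ring by recombination of the 1,3-diradical. C1 and C3 are necessarily cis to each other; their sense relative to C10 depends on which face of C3 the acyl carbon bridges. The trans-fused acetal holds ring B in the chair with the C10 methyl axial, which fixes ring A in the half-chair where C9 is pseudoaxial and C4 lies on the face away from the methyl; bridging there pushes C2 to the methyl face, as the target requires. Sensitisation is needed to suppress the singlet 1,3-acyl shift and α-cleavage. The anisyl acetal is transparent at 300 nm in acetone and ring B carries no second chromophore.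

Step 17
Reactants: 21 (1R,3S,5S,8R,9R,10S) tricyclic ketone: cyclopropane C1–C2–C3 fused to the C4 cyclopentanone, C2 on the face of the C10 methyl, ring B and its acetal unchanged
Product: 22 the C4 enol triflate (C4=C5) of 21
Conditions: KN(SiMe3)2, THF, −78 °C; PhNTf2, −78 → 0 °C; aqueous NH4Cl
Reagents that add atoms: N-phenylbis(trifluoromethanesulfonimide), O=S(=O)(N(c1ccccc1)S(=O)(=O)C(F)(F)F)C(F)(F)F
Why: Enolate O-triflation. C5–H is the only enolisable position, since an enolate towards the cyclopropane carbon C3 would be a bridgehead alkene, so the C4=C5 bond and the coupling handle are installed regiospecifically.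

Step 18
Reactants: 22 the C4 enol triflate (C4=C5) of 21
Product: 23 the C8 alcohol with a 4-methoxybenzyl ether on O9
Conditions: i-Bu2AlH (3 equiv), CH2Cl2, −78 → 0 °C; aqueous KNaC4H4O6 (potassium sodium tartrate) work-up
Reagents that add atoms: none
Why: Reductive opening of the arylidene acetal. The aluminium binds the less hindered O8, that C–O bond breaks and hydride caps the oxocarbenium ion, leaving the benzyl ether on the neopentyl O9; the alkenyl triflate is inert to the hydride at low temperature.

Step 19
Reactants: 23 the C8 alcohol with a 4-methoxybenzyl ether on O9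
Product: 24 the C8 ketone with a 4-methoxybenzyl ether on O9
Conditions: Dess–Martin periodinane, NaHCO3, CH2Cl2, rt
Reagents that add atoms: none
Why: Periodinane oxidation of the secondary alcohol under neutral conditions; the α-alkoxy centre C9 is not epimerised.

Step 20
Reactants: 24 the C8 ketone with a 4-methoxybenzyl ether on O9; 25 tert-butyl 2-bromopropanoate (racemic)
Product: 26 the γ-keto ester with the CH(CH3)CO2t-Bu group on C7 cis to the C9 oxygen (C11 epimers)
Conditions: LiN(i-Pr)2, THF, −78 °C; 25, DMPU, −78 → −20 °C; then DBU (cat.), CH2Cl2, rt
Reagents that add atoms: none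
Why: Kinetic deprotonation takes the unhindered C7–H and not the alkoxy-bearing C9–H, and the enolate is alkylated by the α-bromo ester (SN2). Brief equilibration with DBU gives the more stable 2,6-cis ketone, the epimer that can lactonise in step 21.

Step 21
Reactants: 26 the γ-keto ester with the CH(CH3)CO2t-Bu group on C7 cis to the C9 oxygen (C11 epimers)
Product: 28 bridged keto-lactone (δ-lactone from C12 to O9 spanning C7 and C9; C11 epimers), via hydroxy acid 27 (not isolated)
Conditions: CF3CO2H, anisole, CH2Cl2, 0 °C → rt; evaporate; EDC·HCl, DMAP, CH2Cl2 (2 mM), rt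
Reagents that add atoms: none
Why: Acid removes the benzyl ether and the tert-butyl ester together; carbodiimide lactonisation then closes a six-membered ring onto the C9 hydroxyl once both groups turn axial. The lactone makes C7 and C9 bridgeheads, which protects the ketone from enolisation and exposes one face of C11.

Step 22
Reactants: 28 bridged keto-lactone (δ-lactone from C12 to O9 spanning C7 and C9; C11 epimers)
Product: 29 the C11 iodomethyl lactone with (R)-configured quaternary C11
Conditions: KN(SiMe3)2, THF, −78 °C; CH2I2 (5 equiv), DMPU, −78 → −20 °C
Reagents that add atoms: diiodomethane, ICI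
Why: Enolate alkylation. Only C11–H is acidic, because the ketone lies between two bridgeheads, and a silazide base avoids hydride transfer to that ketone. The electrophile approaches the enolate from the face turned away from the C6–C5–C10 bridge (exo), which places CH2I and the methyl group as in the target and sets C11.

Step 23
Reactants: 29 the C11 iodomethyl lactone with (R)-configured quaternary C11
Product: 30 the C9 hydroxy C8 keto methyl ester carrying C(CH3)(CO2CH3)(CH2I) on C7
Conditions: HCl (1.25 M in MeOH), 50 °C
Reagents that add atoms: methanol, CO
Why: Acid-catalysed transesterification opens the strained bridged lactone to the methyl ester and the free C9 hydroxyl. Base is avoided because the C7 enolate of the product would close a cyclopropane onto the iodide.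

Step 24
Reactants: 30 the C9 hydroxy C8 keto methyl ester carrying C(CH3)(CO2CH3)(CH2I) on C7
Product: 31 the C9 triethylsilyl ether of 30
Conditions: Et3SiOTf, 2,6-lutidine, CH2Cl2, −78 → 0 °C
Reagents that add atoms: triethylsilyl trifluoromethanesulfonate, CC[Si](CC)(CC)OS(=O)(=O)C(F)(F)F
Why: Silylation of the hindered α-hydroxy ketone; it blocks enediol formation in step 25 and protonolysis of the organozinc reagents in steps 27 and 29.

Step 25
Reactants: 31 the C9 triethylsilyl ether of 30
Product: 32 the dienone monomer: C4 triflate, C4=C5, C6=C7, C8 ketone, C9 silyl ether, (R)-C11 with methyl, methyl ester and iodomethyl (C15')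
Conditions: DDQ, 1,4-dioxane, 80 °C
Reagents that add atoms: none
Why: Quinone dehydrogenation. The C6 hydrogens are allylic to both the C7=C8 enol and the C4=C5 bond, so hydride abstraction there gives the linear dienone; the C9 side of the ketone has no β-hydrogen and cannot react.

Step 26
Reactants: 32 the dienone monomer: C4 triflate, C4=C5, C6=C7, C8 ketone, C9 silyl ether, (R)-C11 with methyl, methyl ester and iodomethyl (C15')
Product: 33 the C4 trimethylstannyl analogue of 32 (Me3Sn in place of the triflate, C15' iodide kept)
Conditions: Me3SnSnMe3 (1.2 equiv), Pd(PPh3)4 (5 mol%), LiCl (3 equiv), THF, 60 °C, dark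
Reagents that add atoms: hexamethylditin, C[Sn](C)(C)[Sn](C)(C)C
Why: Palladium-catalysed stannylation of an alkenyl triflate with a distannane; zerovalent palladium inserts into the activated dienyl C–O bond far faster than into the neopentyl C–I bond. The tin group masks C4 of the half that will serve as the nucleophile and is exchanged for bromine in step 28.

Step 27
Reactants: 33 the C4 trimethylstannyl analogue of 32 (Me3Sn in place of the triflate, C15' iodide kept); 32 the dienone monomer: C4 triflate, C4=C5, C6=C7, C8 ketone, C9 silyl ether, (R)-C11 with methyl, methyl ester and iodomethyl (C15')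
Product: 35 the linear head-to-tail dimer with a C4 trimethylstannyl terminus and a C15' iodide terminus, via stannyl alkylzinc iodide 34 (not isolated)
Conditions: 33, Zn dust (activated with BrCH2CH2Br and Me3SiCl), DMA, 40 °C; filtered from excess Zn; then 32 (1.0 equiv), Pd2(dba)3 (2.5 mol%), SPhos (6 mol%), THF–DMA, rt
Reagents that add atoms: none
Why: Negishi coupling of an ester-flanked alkylzinc iodide with an activated alkenyl triflate, a known sp3–sp2 coupling; C11 has no hydrogen, so β-hydride elimination is impossible. Zinc transmetalates much faster than the hindered alkenylstannane in the absence of chloride or copper additives, and the palladium/SPhos catalyst adds to the triflate and not to the neopentyl iodide of 32, so the reaction stops at the head-to-tail dimer. No stereocentre is formed.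

Step 28
Reactants: 35 the linear head-to-tail dimer with a C4 trimethylstannyl terminus and a C15' iodide terminus
Product: 36 the linear head-to-tail dimer with a C4 bromide terminus and a C15' iodide terminus
Conditions: N-bromosuccinimide (1.05 equiv), MeCN–CH2Cl2, 0 °C, dark
Reagents that add atoms: N-bromosuccinimide, O=C1CCC(=O)N1Br
Why: Bromodestannylation, an ipso electrophilic substitution at the C–Sn bond that leaves the double bond in place; the electron-poor diene and the alkyl iodide do not react with the reagent at 0 °C. A bromide is chosen over an iodide because zinc dust does not insert into alkenyl bromides under the conditions of step 29.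

Step 29
Reactants: 36 the linear head-to-tail dimer with a C4 bromide terminus and a C15' iodide terminus
Product: 38 the 9,9'-bis(triethylsilyl) ether of cycloshizukaol A, via bromo alkylzinc iodide 37 (not isolated)
Conditions: Zn dust (activated with BrCH2CH2Br and Me3SiCl), DMA, 40 °C; filtered from excess Zn; slow addition to Pd2(dba)3 (5 mol%), SPhos (12 mol%), THF–DMA, 60 °C (final 1 mM)
Reagents that add atoms: none
Why: Intramolecular Negishi coupling of the alkylzinc iodide with the alkenyl bromide closes the twelve-membered ring, a macrocyclization by sp3–sp2 cross-coupling run under high dilution. No stereocentre is formed, and two homochiral halves joined head to tail can only give the C2-symmetric macrocycle.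

Step 30
Reactants: 38 the 9,9'-bis(triethylsilyl) ether of cycloshizukaol A
Product: 39 cycloshizukaol A
Conditions: HF·pyridine, THF, 0 °C → rt
Reagents that add atoms: none
Why: Fluoride-mediated desilylation under buffered acidic conditions, which spare the dienone, the α-ketol and the methyl esters.

## Compound list

1 | (Z)-3-methylpent-2-en-4-yn-1-ol | C#C/C(C)=C\CO | starting material
2 | (Z)-trimethyl{[3-methyl-5-(trimethylsilyl)pent-2-en-4-yn-1-yl]oxy}silane | C[Si](C)(C)C#C/C(C)=C\CO[Si](C)(C)C | intermediate
3 | (Z)-3-methyl-5-(trimethylsilyl)pent-2-en-4-yn-1-ol | C[Si](C)(C)C#C/C(C)=C\CO | intermediate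
4 | hex-5-enoic acid | C=CCCCC(=O)O | starting material
5 | (Z)-3-methyl-5-(trimethylsilyl)pent-2-en-4-yn-1-yl hex-5-enoate | C=CCCCC(=O)OC/C=C(C)\C#C[Si](C)(C)C | intermediate
6 | boron ketene acetal of 5 (Z by sequence rule), boron bearing the (4R,5R)-4,5-diphenyl-1,3-bis{[3,5-bis(trifluoromethyl)phenyl]sulfonyl}-1,3,2-diazaborolidine unit, butenyl chain cis to the allyloxy oxygen and trans to O–B | C=CCC/C=C(/OB1N(S(=O)(=O)c2cc(C(F)(F)F)cc(C(F)(F)F)c2)[C@H](c2ccccc2)[C@@H](c2ccccc2)N1S(=O)(=O)c1cc(C(F)(F)F)cc(C(F)(F)F)c1)OC/C=C(C)\C#C[Si](C)(C)C | intermediate
7 | (2S,3R)-2-(but-3-en-1-yl)-3-methyl-3-[(trimethylsilyl)ethynyl]pent-4-enoic acid | OC(=O)[C@@H](CCC=C)[C@@](C)(C=C)C#C[Si](C)(C)C | intermediate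
8 | (2S,3R)-2-(but-3-en-1-yl)-3-methyl-3-[(trimethylsilyl)ethynyl]pent-4-en-1-ol | OC[C@@H](CCC=C)[C@@](C)(C=C)C#C[Si](C)(C)C | intermediate
9 | (2S,3R)-2-(but-3-en-1-yl)-3-methyl-3-[(trimethylsilyl)ethynyl]pent-4-en-1-yl acetate | CC(=O)OC[C@@H](CCC=C)[C@@](C)(C=C)C#C[Si](C)(C)C | intermediate
10 | [(1S,2R)-2-methyl-2-[(trimethylsilyl)ethynyl]cyclohex-3-en-1-yl]methyl acetate | CC(=O)OC[C@H]1CCC=C[C@@]1(C)C#C[Si](C)(C)C | intermediate
11 | C8–C9 epoxide of 10, oxirane oxygen cis to the C10 methyl | CC(=O)OC[C@H]1CC[C@@H]2O[C@@H]2[C@@]1(C)C#C[Si](C)(C)C | intermediate
12 | [(1S,2R,3R,4R)-3,4-dihydroxy-2-methyl-2-[(trimethylsilyl)ethynyl]cyclohexyl]methyl acetate | CC(=O)OC[C@H]1CC[C@@H](O)[C@H](O)[C@@]1(C)C#C[Si](C)(C)C | intermediate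
13 | 4-methoxybenzylidene acetal of 12 (trans-fused dioxolane on O8 and O9) | CC(=O)OC[C@H]1CC[C@@H](OC(c2ccc(OC)cc2)O3)[C@H]3[C@@]1(C)C#C[Si](C)(C)C | intermediate
14 | primary alcohol with C10 ethynyl group, O8/O9 4-methoxybenzylidene acetal | OC[C@H]1CC[C@@H](OC(c2ccc(OC)cc2)O3)[C@H]3[C@@]1(C)C#C | intermediate
15 | primary alcohol with C10 vinyl group, O8/O9 4-methoxybenzylidene acetal | OC[C@H]1CC[C@@H](OC(c2ccc(OC)cc2)O3)[C@H]3[C@@]1(C)C=C | intermediate
16 | C4 aldehyde, formyl on C5 cis to the C10 vinyl group | O=C[C@H]1CC[C@@H](OC(c2ccc(OC)cc2)O3)[C@H]3[C@@]1(C)C=C | intermediate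
17 | allylmagnesium bromide | C=CC[Mg]Br | starting material
18 | C4 homoallylic alcohols (carbinol epimers) | C=CCC(O)[C@H]1CC[C@@H](OC(c2ccc(OC)cc2)O3)[C@H]3[C@@]1(C)C=C | intermediate
19 | cis-fused octalinols, C1=C3 alkene, C4–OH epimers | OC1CC=C[C@]2(C)[C@@H](OC(c3ccc(OC)cc3)O4)[C@H]4CC[C@H]12 | intermediate
20 | (5S,8R,9R,10S) cis-fused β,γ-unsaturated decalone, O8/O9 4-methoxybenzylidene acetal (key-step precursor) | O=C1CC=C[C@]2(C)[C@@H](OC(c3ccc(OC)cc3)O4)[C@H]4CC[C@H]12 | intermediate
21 | (1R,3S,5S,8R,9R,10S) cyclopropane-fused tricyclic C4 ketone, O8/O9 4-methoxybenzylidene acetal (key-step product) | O=C1[C@H]2C[C@H]2[C@]2(C)[C@@H](OC(c3ccc(OC)cc3)O4)[C@H]4CC[C@H]12 | intermediate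
22 | C4 enol triflate of 21 (C4=C5) | FC(F)(F)S(=O)(=O)OC1=C2CC[C@@H](OC(c3ccc(OC)cc3)O4)[C@H]4[C@@]2(C)[C@@H]2C[C@H]12 | intermediate
23 | C8 alcohol, O9 4-methoxybenzyl ether, C4 triflate | FC(F)(F)S(=O)(=O)OC1=C2CC[C@@H](O)[C@H](OCc3ccc(OC)cc3)[C@@]2(C)[C@@H]2C[C@H]12 | intermediate
24 | C8 ketone, O9 4-methoxybenzyl ether, C4 triflate | FC(F)(F)S(=O)(=O)OC1=C2CCC(=O)[C@H](OCc3ccc(OC)cc3)[C@@]2(C)[C@@H]2C[C@H]12 | intermediate
25 | tert-butyl 2-bromopropanoate (racemic) | CC(Br)C(=O)OC(C)(C)C | starting material
26 | γ-keto tert-butyl ester, side chain on C7 cis to O9, C11 epimers | FC(F)(F)S(=O)(=O)OC1=C2C[C@H](C(C)C(=O)OC(C)(C)C)C(=O)[C@H](OCc3ccc(OC)cc3)[C@@]2(C)[C@@H]2C[C@H]12 | intermediate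
27 | C9 hydroxy γ-keto acid, C11 epimers | FC(F)(F)S(=O)(=O)OC1=C2C[C@H](C(C)C(=O)O)C(=O)[C@H](O)[C@@]2(C)[C@@H]2C[C@H]12 | intermediate
28 | bridged keto-lactone (C12 to O9), C11 epimers | FC(F)(F)S(=O)(=O)OC1=C2C[C@@H]3C(C)C(=O)O[C@@H](C3=O)[C@@]2(C)[C@@H]2C[C@H]12 | intermediate
29 | bridged keto-lactone with (R)-C11 bearing methyl and iodomethyl | FC(F)(F)S(=O)(=O)OC1=C2C[C@@H]3[C@@](C)(CI)C(=O)O[C@@H](C3=O)[C@@]2(C)[C@@H]2C[C@H]12 | intermediate
30 | C9 hydroxy C8 keto methyl ester with C(CH3)(CO2CH3)(CH2I) on C7 | FC(F)(F)S(=O)(=O)OC1=C2C[C@H]([C@](C)(C(=O)OC)CI)C(=O)[C@H](O)[C@@]2(C)[C@@H]2C[C@H]12 | intermediate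
31 | C9 triethylsilyl ether of 30 | FC(F)(F)S(=O)(=O)OC1=C2C[C@H]([C@](C)(C(=O)OC)CI)C(=O)[C@H](O[Si](CC)(CC)CC)[C@@]2(C)[C@@H]2C[C@H]12 | intermediate
32 | dienone monomer (C4 triflate, C9 silyl ether, C15' iodide) | FC(F)(F)S(=O)(=O)OC1=C2C=C([C@](C)(C(=O)OC)CI)C(=O)[C@H](O[Si](CC)(CC)CC)[C@@]2(C)[C@@H]2C[C@H]12 | intermediate
33 | C4 trimethylstannyl analogue of 32 (C15' iodide kept) | C[Sn](C)(C)C1=C2C=C([C@](C)(C(=O)OC)CI)C(=O)[C@H](O[Si](CC)(CC)CC)[C@@]2(C)[C@@H]2C[C@H]12 | intermediate
34 | alkylzinc iodide of 33 | C[Sn](C)(C)C1=C2C=C([C@](C)(C(=O)OC)C[Zn]I)C(=O)[C@H](O[Si](CC)(CC)CC)[C@@]2(C)[C@@H]2C[C@H]12 | intermediate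
35 | linear head-to-tail dimer with C4 trimethylstannyl and C15' iodide termini | C[Sn](C)(C)C1=C2C=C([C@](C)(C(=O)OC)CC3=C4C=C([C@](C)(C(=O)OC)CI)C(=O)[C@H](O[Si](CC)(CC)CC)[C@@]4(C)[C@@H]4C[C@H]34)C(=O)[C@H](O[Si](CC)(CC)CC)[C@@]2(C)[C@@H]2C[C@H]12 | intermediate
36 | linear head-to-tail dimer with C4 bromide and C15' iodide termini | BrC1=C2C=C([C@](C)(C(=O)OC)CC3=C4C=C([C@](C)(C(=O)OC)CI)C(=O)[C@H](O[Si](CC)(CC)CC)[C@@]4(C)[C@@H]4C[C@H]34)C(=O)[C@H](O[Si](CC)(CC)CC)[C@@]2(C)[C@@H]2C[C@H]12 | intermediate
37 | alkylzinc iodide of 36 | BrC1=C2C=C([C@](C)(C(=O)OC)CC3=C4C=C([C@](C)(C(=O)OC)C[Zn]I)C(=O)[C@H](O[Si](CC)(CC)CC)[C@@]4(C)[C@@H]4C[C@H]34)C(=O)[C@H](O[Si](CC)(CC)CC)[C@@]2(C)[C@@H]2C[C@H]12 | intermediate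
38 | 9,9'-bis(triethylsilyl) ether of cycloshizukaol A | COC(=O)[C@]1(C)CC2=C3C=C(C(=O)[C@H](O[Si](CC)(CC)CC)[C@@]3(C)[C@@H]3C[C@H]23)[C@](C)(C(=O)OC)CC2=C3C=C1C(=O)[C@H](O[Si](CC)(CC)CC)[C@@]3(C)[C@@H]1C[C@H]21 | intermediate
39 | cycloshizukaol A | COC(=O)[C@]1(C)CC2=C3C=C(C(=O)[C@H](O)[C@@]3(C)[C@@H]3C[C@H]23)[C@](C)(C(=O)OC)CC2=C3C=C1C(=O)[C@H](O)[C@@]3(C)[C@@H]1C[C@H]21 | target

## Step count and least certain steps

Total: 30 steps. Longest linear sequence: 30 steps (1 to 39). Compounds 4, 17 and 25 are commercial and enter directly; monomer 32 enters twice, once through stannane 33 and once unchanged in step 27.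

**Step 16 (key step).** Three things may go wrong.
- Part of the material may react from the singlet state or by direct absorption and undergo the 1,3-acyl shift or α-cleavage.
- The carbonyl triplet may abstract the activated C9 hydrogen.
- Bridging may occur on the wrong face of C3 if the trans-acetal holds ring B less firmly than assumed, which would place C2 anti to the methyl.

The fallback avoids photochemistry. Aldehyde 16 would be oxidised with NaClO2 to the carboxylic acid F1, converted through its mixed anhydride with diazomethane into the diazoketone F2, and treated with Rh2(OAc)4. Intramolecular cyclopropanation of the C10 vinyl group by the keto-carbenoid would give the bicyclo[3.1.0]hexanone directly, with C2 on the open convex face. The route is rejoined at 21.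

**Step 29.** Coupling between two molecules of the zinc reagent may outrun ring closure, because the open dimer must fold before its two ends meet. Zinc may also attack the dienyl bromide, and the organozinc may be lost by protonolysis during the slow addition. The fallback closes the ring without a preformed organometallic. Bromo iodide 36 would be treated with NiBr2(MeOCH2CH2OMe), 4,4'-di-tert-butyl-2,2'-bipyridine and Mn powder in DMA at high dilution. This is a nickel-catalysed reductive cross-electrophile coupling, in which the alkenylnickel species formed from the bromide captures the C15' radical formed from the iodide. The path sets out from 36 and rejoins the route at 38; no new compound lies on it (F0).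

**Step 27.** Tin-to-palladium transmetalation may compete with zinc and join two C4 carbons. Palladium may insert into the neopentyl iodide, and zinc dust carried over would turn 32 into a second nucleophile. The same tolerance of the alkyl iodide is asked of step 26. The fallback gives up the differentiation of the two halves. Monomer 32 would be converted with activated zinc in DMA into the alkylzinc iodide F3 and added slowly to Pd2(dba)3 and SPhos at high dilution. Two molecules would couple head to tail to the linear dimer F4 (C4 triflate and alkylzinc iodide termini), which closes the ring in the same flask. The route is rejoined at 38.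

**Step 22.** Substitution on diiodomethane by a hindered, fully substituted enolate may be slow, and iodine transfer to the enolate may compete. In the fallback, 28 would be hydroxymethylated with monomeric formaldehyde (same base, same exo face) to the hydroxymethyl lactone F5. This would be opened with HCl in methanol to the diol ester F6, and the primary neopentyl alcohol converted with I2, PPh3 and imidazole into the iodide. The route is rejoined at 30.

**Step 21.** Activation of the γ-keto acid may lead to acylation of the ketone enol (an enol lactone) in place of the hindered C9 hydroxyl, and the diaxial arrangement needed for the bridge may be reached too slowly. The fallback reverses the order of bond formation. Ketone 24 would be debenzylated with DDQ to the α-hydroxy ketone F7 and acylated with 2-bromopropanoyl bromide to the ester F8. The C7 enolate (LiN(SiMe3)2, THF–DMPU) would then be alkylated intramolecularly by the tethered α-bromo ester in a six-membered closure, rejoining the route at 28.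

**Step 3.** Enantio- and diastereoselectivity may be lowered if the boron enolate geometry is not uniform, or if a boat transition state competes because of the axial alkynyl group. The rearrangement to a quaternary centre may also be slow. In the fallback, ester 5 would be rearranged without a chiral controller (LiN(i-Pr)2, Me3SiCl, THF) through the silyl ketene acetal F9 to racemic 7. The acid would be resolved by crystallisation of its 1-phenylethylammonium salt F10 (made with whichever enantiomer of the amine carries (2S,3R)-7). Acidification rejoins the route at 7.

## Further compounds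

F1 | step 16 | carboxylic acid from 16 (CO2H on C5, C10 vinyl, O8/O9 4-methoxybenzylidene acetal) | OC(=O)[C@H]1CC[C@@H](OC(c2ccc(OC)cc2)O3)[C@H]3[C@@]1(C)C=C
F2 | step 16 | diazoketone from F1 | [N-]=[N+]=CC(=O)[C@H]1CC[C@@H](OC(c2ccc(OC)cc2)O3)[C@H]3[C@@]1(C)C=C
F0 | step 29 | none | none
F3 | step 27 | alkylzinc iodide of 32 | FC(F)(F)S(=O)(=O)OC1=C2C=C([C@](C)(C(=O)OC)C[Zn]I)C(=O)[C@H](O[Si](CC)(CC)CC)[C@@]2(C)[C@@H]2C[C@H]12
F4 | step 27 | linear head-to-tail dimer with C4 triflate and alkylzinc iodide termini | FC(F)(F)S(=O)(=O)OC1=C2C=C([C@](C)(C(=O)OC)CC3=C4C=C([C@](C)(C(=O)OC)C[Zn]I)C(=O)[C@H](O[Si](CC)(CC)CC)[C@@]4(C)[C@@H]4C[C@H]34)C(=O)[C@H](O[Si](CC)(CC)CC)[C@@]2(C)[C@@H]2C[C@H]12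
F5 | step 22 | bridged keto-lactone with C11 bearing methyl and hydroxymethyl | FC(F)(F)S(=O)(=O)OC1=C2C[C@@H]3[C@@](C)(CO)C(=O)O[C@@H](C3=O)[C@@]2(C)[C@@H]2C[C@H]12
F6 | step 22 | C9 hydroxy C8 keto methyl ester with C(CH3)(CO2CH3)(CH2OH) on C7 | FC(F)(F)S(=O)(=O)OC1=C2C[C@H]([C@](C)(C(=O)OC)CO)C(=O)[C@H](O)[C@@]2(C)[C@@H]2C[C@H]12
F7 | step 21 | C9 hydroxy C8 ketone, C4 triflate | FC(F)(F)S(=O)(=O)OC1=C2CCC(=O)[C@H](O)[C@@]2(C)[C@@H]2C[C@H]12
F8 | step 21 | C9 2-bromopropanoate of F7 | FC(F)(F)S(=O)(=O)OC1=C2CCC(=O)[C@H](OC(=O)C(C)Br)[C@@]2(C)[C@@H]2C[C@H]12
F9 | step 3 | E-trimethylsilyl ketene acetal of 5 (butenyl chain cis to the allyloxy oxygen) | C=CCC/C=C(/O[Si](C)(C)C)OC/C=C(C)\C#C[Si](C)(C)C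
F10 | step 3 | 1-phenylethylammonium salt of 7 (one enantiomer of the amine, whose configuration the SMILES omits) | [O-]C(=O)[C@@H](CCC=C)[C@@](C)(C=C)C#C[Si](C)(C)C.CC([NH3+])c1ccccc1
A1 | alternative 1 | C4 triflate α-hydroxy dienone tricycle | FC(F)(F)S(=O)(=O)OC1=C2C=C([C@](C)(C(=O)OC)CO[Si](C)(C)C(C)(C)C)C(=O)[C@H](O)[C@@]2(C)[C@@H]2C[C@H]12
A2 | alternative 2 | C9 boronate, C4 ketal lindenane tricycle | C1COC2(O1)[C@H]3C=C([C@](C)(C(=O)OC)CO[Si](C)(C)C(C)(C)C)[C@@H](O[Si](C)(C)C(C)(C)C)[C@H](B4OC(C)(C)C(C)(C)O4)[C@@]3(C)[C@@H]3C[C@H]23
A3 | alternative 3 | oxa-bridged tetracyclic adduct | O=C1[C@H]2[C@@H]3O[C@@H](C(O[Si](C)(C)C(C)(C)C)=C3[C@](C)(C(=O)OC)CO[Si](C)(C)C(C)(C)C)[C@@]2(C)[C@@H]2C[C@H]12
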